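## Analysis of the target

Numbering used throughout: C1 ketone, C2=C3 (C3 carries a methyl), C4, C5, C6 (gem-dimethyl), C7 (3-methylbutanoate), C8, C9 (tiglate), C10 (quaternary, methyl), C11.

- **Ring system.** Compound 20 is a longipinane. A cyclobutane C4–C5–C11–C10 has its corners C4 and C11 spanned by the enone bridge C1–C2=C3 (a verbenone-like bicyclo[3.1.1]heptenone). Its other corners C5 and C10 are spanned by the four-carbon bridge C6–C7–C8–C9, which closes the seven-membered ring.
- **Stereocentres.** C4, C5, C10 and C11 belong to the cage and can exist in only one relative arrangement, so together they are one decision: the enantiomer of the cage. C7 and C9 are both R. Their oxygens are trans across C8, with O7 on the side of C4 and O9 on the side of C11.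
- **Sensitive groups.** The strained cyclobutane sits next to carbonyl groups and is open to cationic shifts in acid, ring opening by one-electron reductants and acyl shifts under UV light. There is also the enone, and two different esters on neopentylic secondary carbons, one of them unsaturated.
- **Why it is hard.** The cage carries the quaternary centres C6 and C10 on or next to a four-membered ring. The C7/C9 pair sits on a bridge the cage hardly differentiates: an approximate mirror plane exchanges C4 with C11, and only the remote C1/C3 substitution breaks it. C7 and C9 themselves differ only in their quaternary neighbours.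
- **Feature the plan rests on.** The fifteen skeletal carbons are one unbranched head-to-tail farnesyl chain. C5 is its oxygen-bearing terminus, and three bonds (C5–C6, C5–C11, C4–C10) fold it into all three rings.
- **Consequence.** A cyclase that makes these bonds delivers the cage and its four stereocentres at once, but as a hydrocarbon. Every oxygen has to be introduced afterwards.

## Retrosynthetic reasoning

**20 to 17 and 18.** The C9–O acyl bond is cut last. The tiglate is the group least tolerant of radicals, hydride donors and nucleophiles, so it is attached when nothing else remains to be done. The forward reaction must acylate a neopentylic secondary alcohol without moving the C7 ester.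

**17 to 14 and 15.** The O7–acyl bond and the C9–H bond are cut together. An aldehyde (15) bound to O7 as a hemiacetal can hand its hydrogen to a C9 carbonyl and end up as the C7 ester. This one operation sets C9 from C7 (trans), installs the 3-methylbutanoate and leaves O9 free, so the two oxygens never need to be told apart by sterics. It also leaves the C1 enone alone, which an external hydride reagent would not.

**14 to 12.** The C7–O bond is cut back to a C7=C8–C9=O enone. The cage does not bias the faces of C7, so this centre has to be set by a chiral catalyst. Conjugate addition of a boron nucleophile followed by oxidation does that on a cyclic enone. The C1 enone is β,β-disubstituted and should stay out.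

**12 to 10.** The C9 carbonyl is traced to a C8=C9 alkene by an ene-type oxygenation with allylic transposition. This works because C10 is quaternary: the only allylic hydrogens are on C7, so oxygen can only arrive at C9 and the alkene can only move to C7=C8.

**10 to 9 to 7.** The C8=C9 alkene comes from a C8 ketone through its enol triflate. The ketone is a relay. C8 is the one position of the bridge that an undirected C–H oxidation can be expected to find, and from there the functionality is walked to C9 and C7. The forward step must enolize toward C9 and not C7.

**7 to 6.** The C8 carbonyl is cut to a C–H bond. The forward reaction is a methylene oxidation that must prefer C8 over the neopentylic C7 and C9 and over the cage C–H bonds.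

**6 to 5.** The C1 carbonyl is cut to the allylic methylene of the hydrocarbon. This oxidation comes first on purpose: as an enone the C2=C3 bond is electron-poor and survives the electrophilic oxidations of steps 5 and 8.

**5 to 3.** The bonds C5–C6, C5–C11 and C4–C10 are cut together, which unfolds the tricycle into the acyclic diphosphate 3. No stepwise construction makes the four cage stereocentres and the cyclobutane as cheaply. The forward reaction needs one folding mode of the chain and must stop at the cyclobutane stage.

**3 to 2 to 1.** The diphosphate is cut at C–O to the allylic chloride 2 and this to the alcohol 1, which is bought. Two reliable steps place the risk of the route in the cyclization.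

## Alternatives that were turned down

**Alternative 1:** Wolff ring contraction.
- Disconnection: the cyclobutane bond C10–C11, formed by contracting the five-membered ketone ring of a bicyclo[4.2.1]nonane.
- Forward key step: photolysis of the diazoketone A1 in an alcohol. Loss of N2 and migration of C10 from C1 to C11 give a ketene, trapped as the ester A2.
- For: ring contraction is a dependable entry to strained four-membered rings, driven by nitrogen loss. C7 and C9 already carry their oxygens, differentiated as ester and silyl ether and set on an ordinary seven-membered ring. On this point it is stronger than the chosen plan.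
- Against: A1, with five stereocentres including the quaternary C10, has to be built linearly, and the diazo group must be placed next to a bridgehead. After the contraction the six-membered ring is still missing. In A2, C2 is absent, C1 is an ester and C3 a masked methyl ketone. Closing that ring means a Claisen-type condensation to a β-diketone and then a choice between two similar carbonyls to place the C3 methyl and keep the C1 ketone. The C11 ester must also end up on the correct face for that closure.
- Comparison: a route of well over twice the length that buys chemical control of C7 and C9. The chosen strategy offers instead the whole skeleton with its four cage centres in one step, without protecting groups.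

**Alternative 2:** oxyallyl (4+3) cycloaddition.
- Disconnection: C5–C6 and C9–C10.
- Forward key step: the oxyallyl cation made from the dibromocyclobutanone A3 with Fe2(CO)9 adds to the diene A4 and gives the bicyclo[4.1.1]octenone A5.
- For: it is the most convergent plan. Both quaternary centres C6 and C10 and the seven-membered ring form together, and C7 and C9 arrive oxygenated and distinguishable.
- Against: an oxyallyl cation held in a four-membered ring cannot flatten without severe angle strain and is prone to contract instead of adding. The diene terminus that must bond (C6) carries two methyls, which disfavours the s-cis form and forces bond formation between two fully substituted carbons. Regiochemistry (C6 to C5, not to C10) and the endo/exo relation of C9 to the C11 ester are not secured by anything in A3 or A4. The product is racemic unless C11 of A3 is resolved. The cyclohexenone still has to be annulated onto the C4 ketone and C11 ester of A5.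
- Comparison: shorter on paper than alternative 1, but its key step has the least precedent of all four plans. The key step of the chosen strategy is a characterised transformation.

**Alternative 3:** intramolecular Diels–Alder with a temporary bond.
- Disconnection: C1–C11 and C4–C5, with a temporary C1–C10 bond.
- Forward key step: the tethered cyclopentadiene A6 cyclizes to the norbornene A7. Later the boronate becomes a leaving group and C10 shifts from C1 to C11 as the bridgehead silyl ether collapses to the C1 ketone.
- For: intramolecular Diels–Alder reactions are reliable. C10 is quaternary, so the diene cannot scramble by hydrogen shifts. The endo boron gives the antiperiplanar arrangement for the shift. The enone with its C3 methyl comes out directly, and C7 and C9 are set by acyclic methods. On the enone and on C7/C9 it is stronger than the chosen plan.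
- Against: the tether must close a seven-membered ring through the bridging carbon of a norbornene, with a weak dienophile whose reacting carbon C5 is neopentylic. Enantioenriched A6, with a quaternary stereocentre inside a silyloxydiene, is a long synthesis in itself. The 1,2-shift goes from a bicyclo[2.2.1] to the more strained bicyclo[3.1.1] skeleton, against the usual direction of such rearrangements, with only carbonyl formation to drive it.
- Comparison: the longest route. The chosen strategy reaches the complete skeleton in three steps from a bought alcohol and pays for it with late oxidation of a hydrocarbon, which is handled by the C8 relay and by reagent control at C7.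

Key step: step 3

Assumption: the conifer synthase is taken to release the dextrorotatory (1R,2S,7R,8R) hydrocarbon, the enantiomer that accompanies longifolene in conifer resins; this is the enantiomer drawn for 5 and required by 20.

## Route

Step 1
Reactants: 1 (2E,6E)-farnesol
Product: 2 (2E,6E)-farnesyl chloride
Conditions: NCS, Me2S, CH2Cl2, −30 to 0 °C
Reagents that add atoms: N-chlorosuccinimide, O=C1CCC(=O)N1Cl
Why: Corey–Kim allylic chlorination: the alkoxysulfonium salt is displaced by chloride at the primary carbon (SN2), so neither the 2E geometry nor the position of the double bond changes.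

Step 2
Reactants: 2 (2E,6E)-farnesyl chloride
Product: 3 (2E,6E)-farnesyl diphosphate (isolated as the tris-ammonium salt)
Conditions: (Bu4N)3HP2O7, MeCN, rt; cation-exchange resin (NH4+ form); cellulose chromatography
Reagents that add atoms: tris(tetrabutylammonium) hydrogen diphosphate, CCCC[N+](CCCC)(CCCC)CCCC.CCCC[N+](CCCC)(CCCC)CCCC.CCCC[N+](CCCC)(CCCC)CCCC.OP(=O)([O-])OP(=O)([O-])[O-]
Why: SN2 displacement of the primary allylic chloride by the diphosphate anion in acetonitrile, then cation exchange to the ammonium salt the enzyme accepts; substitution at the terminal carbon leaves the 2E alkene intact.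

Step 3
Reactants: 3 (2E,6E)-farnesyl diphosphate
Product: 5 α-longipinene, via enzyme-bound nerolidyl diphosphate 4 (not isolated)
Conditions: recombinant Norway spruce (Picea abies) longifolene/α-longipinene synthase from E. coli, MgCl2, DTT, HEPES pH 7.2, glycerol, pentane overlay, 30 °C; AgNO3–silica chromatography
Reagents that add atoms: none
Why: Mg2+-assisted ionisation of 3 and return of diphosphate to the tertiary carbon give 4, whose free rotation puts the chain into the cisoid fold; after re-ionisation the distal alkene (C6=C7 in product numbering) attacks the allyl cation terminus C5 (bond C5–C6) to an eleven-membered cation whose charge at C7 is removed by a 1,3-hydride shift from C5. The resulting C5–C4–C3 allyl cation is attacked across the ring by the central alkene (bond C5–C11), which divides the macrocycle into the six- and seven-membered rings and leaves a tertiary cation at C10; the C3=C4 alkene then adds to C10 through C4 (bond C4–C10) and loss of a proton from C2 gives the C2=C3 alkene. The closest known reaction type is the cation–olefin polycyclisation of diphosphate-ionising terpene cyclases, and this conversion is a characterised activity of the conifer enzyme. Ring modes: the macrocycle by an eleven-membered closure onto the allyl cation, the six/seven pair by one transannular bond (6-exo as seen from the six-membered ring), the cyclobutane by a 4-exo capture of the C10 cation in the Markovnikov sense. C4, C5, C10 and C11 are all set by the single chiral fold that the active site imposes; the cage allows only one relative arrangement of the four, so the fold decides the enantiomer. The selectivity that matters is termination: the cascade must stop by deprotonation at C2 and must not run on by further bond shifts to the longifolene skeleton or lose the proton from the C3 methyl, and only the enzyme, not the substrate, controls this. With the spruce enzyme longifolene is the main product and 5 a minor one, so 5 is taken from the pentane extract on AgNO3-impregnated silica, where the exocyclic alkene of longifolene is held back more strongly.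

Step 4
Reactants: 5 α-longipinene
Product: 6 longipin-2-en-1-one
Conditions: CrO3, 3,5-dimethylpyrazole, CH2Cl2, −20 °C
Reagents that add atoms: chromium trioxide, O=[Cr](=O)=O
Why: Allylic oxidation with the CrO3–3,5-dimethylpyrazole complex: C1 is the only allylic methylene, the other ring allylic position C4 being a cyclobutane bridgehead, so the enone forms as in the conversion of α-pinene to verbenone. It is placed here so that the C2=C3 bond is electron-poor before the oxidations that follow.

Step 5
Reactants: 6 longipin-2-en-1-one
Product: 7 longipin-2-ene-1,8-dione
Conditions: quinuclidine, Me4NBF4, HFIP, O2, MeCN, RVC anode/Ni cathode, constant current, rt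
Reagents that add atoms: dioxygen, O=O
Why: Mediated anodic methylene oxygenation: the quinuclidine radical cation abstracts the most hydridic and least hindered hydrogen and O2 traps the radical, the pattern known for a CH2 flanked by two CH2–C(quaternary) units in ring A of drimane lactones. C8 is that methylene here, since C7 and C9 are neopentylic, the cyclobutane C–H bonds are strong and the enone deactivates its own surroundings; the electron-poor C2=C3 bond is a poor partner for the electrophilic radical.

Step 6
Reactants: 7 longipin-2-ene-1,8-dione
Product: 9 1-oxolongipina-2,8-dien-8-yl trifluoromethanesulfonate, via potassium C8=C9 enolate 8 (not isolated)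
Conditions: KN(SiMe3)2, THF, −78 °C; then PhNTf2, −78 to 0 °C
Reagents that add atoms: N-phenylbis(trifluoromethanesulfonimide), O=S(=O)(N(c1ccccc1)S(=O)(=O)C(F)(F)F)C(F)(F)F
Why: Kinetic enolate formation and O-sulfonylation: the base removes a proton from the saturated ketone (the enone has no enolizable α′-hydrogen because C11 is a bridgehead), and of the two α-methylenes C9 is expected to react first, because its quaternary neighbour C10 holds two of its substituents tied back in the cyclobutane whereas C7 lies between the two methyls of C6. No stereocentre is formed.

Step 7
Reactants: 9 1-oxolongipina-2,8-dien-8-yl trifluoromethanesulfonate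
Product: 10 longipina-2,8-dien-1-one
Conditions: Pd(OAc)2, PPh3, HCO2H, Bu3N, DMF, 60 °C
Reagents that add atoms: none
Why: Palladium-catalysed formate reduction of an alkenyl triflate: oxidative addition to zerovalent palladium formed in situ, formate exchange, loss of CO2 and reductive elimination of C8–H. The double bond stays at C8=C9 and the enone is not touched.

Step 8
Reactants: 10 longipina-2,8-dien-1-one
Product: 12 longipina-2,7-diene-1,9-dione, via C9 allylic hydroperoxide 11 (not isolated)
Conditions: O2, tetraphenylporphyrin (cat.), visible light, Ac2O, pyridine, DMAP (cat.), CH2Cl2, rt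
Reagents that add atoms: dioxygen, O=O
Why: Schenck ene reaction followed by Kornblum–DeLaMare dehydration in one pot: singlet oxygen can take an allylic hydrogen only from C7 (C10 is quaternary), so oxygen is delivered to C9 and the alkene moves to C7=C8; acetylation of 11 and base-induced loss of acetic acid give the C9 ketone. Both faces lead to the same product because C9 ends as a carbonyl, and the electron-poor C2=C3 bond does not react with singlet oxygen.

Step 9
Reactants: 12 longipina-2,7-diene-1,9-dione
Product: 14 (7R)-7-hydroxylongipin-2-ene-1,9-dione, via 7-boryl ketone 13 (not isolated)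
Conditions: B2pin2, CuCl (cat.), NaOt-Bu (cat.), 2,3-bis(tert-butylmethylphosphino)quinoxaline (one antipode, cat.), MeOH, THF, rt; then NaBO3·4H2O, THF/H2O, rt
Reagents that add atoms: sodium perborate (the oxygen at C7), [Na+].[Na+].O[B-]1(O)OO[B-](O)(O)OO1; bis(pinacolato)diboron (the boron of 13 only), CC1(C)OB(OC1(C)C)B1OC(C)(C)C(C)(C)O1
Why: Copper-catalysed enantioselective conjugate borylation of a cyclic enone, then C–B oxidation with retention: the ligated copper boryl adds boron to C7 and methanol protonates the copper enolate. The cage hardly distinguishes the two faces of C7, so the ligand decides, and the antipode that borylates the face syn to C4 (7R after oxidation) is used; the β,β-disubstituted C2=C3–C1=O enone is far slower in this addition.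

Step 10
Reactants: 14 (7R)-7-hydroxylongipin-2-ene-1,9-dione; 15 3-methylbutanal
Product: 17 (7R,9R)-9-hydroxy-1-oxolongipin-2-en-7-yl 3-methylbutanoate, via samarium-bound O7 hemiacetal 16 (not isolated)
Conditions: SmI2 (cat., premixed with 15 until decolourised), THF, −10 °C
Reagents that add atoms: none
Why: Evans–Tishchenko reduction: the C7 alkoxide adds to 15, and within a samarium chelate the hemiacetal C–H is passed to the C9 carbonyl on the face that carries O7, so the new hydroxyl comes out trans to O7 (9R) and the aldehyde ends as the C7 3-methylbutanoate. The C1 enone has no neighbouring hydroxyl to anchor the hydride donor, and the same operation tells the two oxygens apart.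

Step 11
Reactants: 17 (7R,9R)-9-hydroxy-1-oxolongipin-2-en-7-yl 3-methylbutanoate; 18 tiglic acid
Product: 20 (7R,9R)-7-(3-methylbutanoyloxy)-9-[(E)-2-methylbut-2-enoyloxy]longipin-2-en-1-one, via tiglic 2,4,6-trichlorobenzoic anhydride 19 (not isolated)
Conditions: 18, 2,4,6-Cl3C6H2COCl, Et3N, THF, rt; then 17, DMAP, toluene, 60 °C
Reagents that add atoms: 2,4,6-trichlorobenzoyl chloride (its aroyl group is carried by 19 only), O=C(Cl)c1c(Cl)cc(Cl)cc1Cl
Why: Yamaguchi esterification: DMAP opens 19 at the less hindered tigloyl carbonyl and the acylpyridinium salt acylates the neopentylic 9-OH. No stereocentre is touched and the E geometry of the tiglate is the stable one.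

## Compound list

1 | (2E,6E)-farnesol | CC(C)=CCC/C(C)=C/CC/C(C)=C/CO | starting material
2 | (2E,6E)-farnesyl chloride | CC(C)=CCC/C(C)=C/CC/C(C)=C/CCl | intermediate
3 | (2E,6E)-farnesyl diphosphate (drawn as the free acid, handled as the tris-ammonium salt) | CC(C)=CCC/C(C)=C/CC/C(C)=C/COP(=O)(O)OP(=O)(O)O | intermediate
4 | (6E)-nerolidyl diphosphate, enzyme-bound tertiary allylic isomer of 3 (configuration at the tertiary carbon fixed by the enzyme, not assigned) | C=CC(C)(CC/C=C(\C)CCC=C(C)C)OP(=O)(O)OP(=O)(O)O | intermediate (not isolated)
5 | α-longipinene, (1R,2S,7R,8R)-2,6,6,9-tetramethyltricyclo[5.4.0.0^2,8]undec-9-ene | C1CCC(C)(C)[C@@H]2[C@H]3CC=C(C)[C@@H]2[C@]31C | intermediate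
6 | longipin-2-en-1-one (cage as in 5) | C1CCC(C)(C)[C@@H]2[C@H]3C(=O)C=C(C)[C@@H]2[C@]31C | intermediate
7 | longipin-2-ene-1,8-dione | C1C(=O)CC(C)(C)[C@@H]2[C@H]3C(=O)C=C(C)[C@@H]2[C@]31C | intermediate
8 | potassium enolate of 7 with the C8=C9 double bond | C1=C([O-])CC(C)(C)[C@@H]2[C@H]3C(=O)C=C(C)[C@@H]2[C@]31C.[K+] | intermediate (not isolated)
9 | 1-oxolongipina-2,8-dien-8-yl trifluoromethanesulfonate | C1=C(OS(=O)(=O)C(F)(F)F)CC(C)(C)[C@@H]2[C@H]3C(=O)C=C(C)[C@@H]2[C@]31C | intermediate
10 | longipina-2,8-dien-1-one | C1=CCC(C)(C)[C@@H]2[C@H]3C(=O)C=C(C)[C@@H]2[C@]31C | intermediate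
11 | 9-hydroperoxylongipina-2,7-dien-1-one (both C9 epimers) | OOC1C=CC(C)(C)[C@@H]2[C@H]3C(=O)C=C(C)[C@@H]2[C@]31C | intermediate (not isolated)
12 | longipina-2,7-diene-1,9-dione | O=C1C=CC(C)(C)[C@@H]2[C@H]3C(=O)C=C(C)[C@@H]2[C@]31C | intermediate
13 | 7-(4,4,5,5-tetramethyl-1,3,2-dioxaborolan-2-yl)longipin-2-ene-1,9-dione, boron on the C7 face syn to C4 | O=C1C[C@@H](B4OC(C)(C)C(C)(C)O4)C(C)(C)[C@@H]2[C@H]3C(=O)C=C(C)[C@@H]2[C@]31C | intermediate (not isolated)
14 | (7R)-7-hydroxylongipin-2-ene-1,9-dione | O=C1C[C@@H](O)C(C)(C)[C@@H]2[C@H]3C(=O)C=C(C)[C@@H]2[C@]31C | intermediate
15 | 3-methylbutanal (isovaleraldehyde) | CC(C)CC=O | starting material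
16 | hemiacetal of 14 and 15 at O7, samarium-bound in the flask (drawn as the free hemiacetal, hemiacetal carbon unassigned) | O=C1C[C@@H](OC(O)CC(C)C)C(C)(C)[C@@H]2[C@H]3C(=O)C=C(C)[C@@H]2[C@]31C | intermediate (not isolated)
17 | (7R,9R)-9-hydroxy-1-oxolongipin-2-en-7-yl 3-methylbutanoate | O[C@@H]1C[C@@H](OC(=O)CC(C)C)C(C)(C)[C@@H]2[C@H]3C(=O)C=C(C)[C@@H]2[C@]31C | intermediate
18 | tiglic acid, (E)-2-methylbut-2-enoic acid | C/C=C(\C)C(=O)O | starting material
19 | tiglic 2,4,6-trichlorobenzoic anhydride | C/C=C(\C)C(=O)OC(=O)c1c(Cl)cc(Cl)cc1Cl | intermediate (not isolated)
20 | (7R,9R)-7-(3-methylbutanoyloxy)-9-[(E)-2-methylbut-2-enoyloxy]longipin-2-en-1-one (CNP0194415.1) | C/C=C(\C)C(=O)O[C@@H]1C[C@@H](OC(=O)CC(C)C)C(C)(C)[C@@H]2[C@H]3C(=O)C=C(C)[C@@H]2[C@]31C | target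

## Step count and least certain steps

Total: 11 steps. Longest linear sequence: 11 steps, from 1 to 20. Compounds 15 and 18 are used as bought.

**Step 3 (key step).** The likely failure is in termination of the cation cascade. The cyclobutane cation is an intermediate on the way to other skeletons, and the known enzyme passes most of it on, so 5 is a minor part of the hydrocarbon mixture and has to be separated. Low turnover and loss of the volatile product add to this. Fallback: move the cyclization into a whole-cell, two-phase fermentation. An E. coli strain carrying a heterologous mevalonate pathway, farnesyl diphosphate synthase and the same synthase gene, grown under a dodecane overlay, makes 3 inside the cell and releases the hydrocarbons into the overlay. This sets out from the sugar feed and no numbered compound, replaces 1 to 3, and comes back at 5 after the same silver-nitrate separation. Throughput then compensates for the unfavourable partition. No new compound is made (F0).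

**Step 5.** Hydrogen abstraction may spread to C7 or to the methyl groups, the ketone may be oxidized further, or the enone may be attacked, giving a mixture. Fallback, from 6 to 10: radical C–H chlorination with N-chloro-N-tert-butyl-3,5-bis(trifluoromethyl)benzamide (Cs2CO3, benzene, visible light, 55 °C). Its bulky amidyl radical chooses on steric grounds and should give 8-chlorolongipin-2-en-1-one F1. Dehydrochlorination with KOt-Bu in THF gives 10 directly, bypassing 7 and 9. If elimination also runs toward C7, the isomeric alkene is handled as described under step 6.

**Step 6.** Enolization may go toward C7 or be unselective, because the two α-methylenes differ only in their quaternary neighbours. Fallback, from 7 to 12: enolization toward C7 gives the regioisomeric triflate 1-oxolongipina-2,7-dien-8-yl trifluoromethanesulfonate F2. The same formate reduction gives longipina-2,7-dien-1-one F3, whose only allylic methylene is C9. The CrO3–3,5-dimethylpyrazole oxidation of step 4 then gives 12 without any transposition. A mixture of 9 and F2 can be separated at the triflate stage and each isomer taken to 12 by its own path.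

**Step 8.** The ene reaction of a cis-disubstituted alkene whose two ends are both next to quaternary carbons may be too slow, leading to bleaching of the sensitizer and incomplete conversion. Fallback, from 10 to 12:
- mCPBA (NaHCO3, CH2Cl2) epoxidizes only the electron-rich C8=C9 bond to 8,9-epoxylongipin-2-en-1-one F4 (either face).
- PhSeNa (from (PhSe)2 and NaBH4 in EtOH) opens it at C8, the carbon that is not neopentylic, to 9-hydroxy-8-(phenylselanyl)longipin-2-en-1-one F5.
- H2O2 oxidation and syn elimination away from the carbinol give 9-hydroxylongipina-2,7-dien-1-one F6.
- Dess–Martin periodinane gives 12, and also restores C1 should borohydride have touched it.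

**Step 9.** Facial selectivity may be poor if the ligand cannot control a β-carbon that sits next to the gem-dimethyl centre. Fallback, from 12 to 14: borylation with an achiral ligand (CuCl, NaOt-Bu, Xantphos, MeOH) and the same oxidation give 14 together with its epimer (7S)-7-hydroxylongipin-2-ene-1,9-dione F7. The two are diastereomers because the cage is single-handed, so they are separated by chromatography. F7 is returned to 12 by mesylation and elimination (MsCl, Et3N, then DBU) and used again.

**Step 10.** The intramolecular hydride transfer may lose to retro-aldol opening of the β-hydroxy ketone, or hemiacetal formation at the hindered O7 may be slow. Any unoxidized SmI2 would also open the cyclobutane next to the C9 ketone. Fallback, from 14 to 20, with reagent control in place of the internal transfer: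
- TBSOTf and 2,6-lutidine give (7R)-7-(tert-butyldimethylsilyloxy)longipin-2-ene-1,9-dione F8.
- Corey–Bakshi–Shibata reduction with (S)-2-methyl-CBS-oxazaborolidine and BH3·SMe2 reduces both ketones. With quaternary C10 as the large group and C8H2 as the small one it is expected to give 9R, in (7R,9R)-7-(tert-butyldimethylsilyloxy)longipin-2-ene-1,9-diol F9 (C1 either way).
- MnO2 reoxidizes only the allylic C1 alcohol, giving (7R,9R)-7-(tert-butyldimethylsilyloxy)-9-hydroxylongipin-2-en-1-one F10.
- Yamaguchi esterification with 18 gives the 9-tiglate (7R,9R)-7-(tert-butyldimethylsilyloxy)-1-oxolongipin-2-en-9-yl (E)-2-methylbut-2-enoate F11.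
- HF·pyridine frees (7R,9R)-7-hydroxy-1-oxolongipin-2-en-9-yl (E)-2-methylbut-2-enoate F12.
- 3-Methylbutanoyl chloride, pyridine and DMAP give 20.

## Further compounds

F0 | step 3 | none | none
F1 | step 5 | 8-chlorolongipin-2-en-1-one (C8 epimers) | C1C(Cl)CC(C)(C)[C@@H]2[C@H]3C(=O)C=C(C)[C@@H]2[C@]31C
F2 | step 6 | 1-oxolongipina-2,7-dien-8-yl trifluoromethanesulfonate | C1C(OS(=O)(=O)C(F)(F)F)=CC(C)(C)[C@@H]2[C@H]3C(=O)C=C(C)[C@@H]2[C@]31C
F3 | step 6 | longipina-2,7-dien-1-one | C1C=CC(C)(C)[C@@H]2[C@H]3C(=O)C=C(C)[C@@H]2[C@]31C
F4 | step 8 | 8,9-epoxylongipin-2-en-1-one (either face) | O1C2C1CC(C)(C)[C@@H]3[C@H]4C(=O)C=C(C)[C@@H]3[C@]42C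
F5 | step 8 | 9-hydroxy-8-(phenylselanyl)longipin-2-en-1-one (trans, either face) | OC1C([Se]c2ccccc2)CC(C)(C)[C@@H]3[C@H]4C(=O)C=C(C)[C@@H]3[C@]41C
F6 | step 8 | 9-hydroxylongipina-2,7-dien-1-one (C9 epimers) | OC1C=CC(C)(C)[C@@H]2[C@H]3C(=O)C=C(C)[C@@H]2[C@]31C
F7 | step 9 | (7S)-7-hydroxylongipin-2-ene-1,9-dione | O=C1C[C@H](O)C(C)(C)[C@@H]2[C@H]3C(=O)C=C(C)[C@@H]2[C@]31C
F8 | step 10 | (7R)-7-(tert-butyldimethylsilyloxy)longipin-2-ene-1,9-dione | O=C1C[C@@H](O[Si](C)(C)C(C)(C)C)C(C)(C)[C@@H]2[C@H]3C(=O)C=C(C)[C@@H]2[C@]31C
F9 | step 10 | (7R,9R)-7-(tert-butyldimethylsilyloxy)longipin-2-ene-1,9-diol (C1 epimers) | O[C@@H]1C[C@@H](O[Si](C)(C)C(C)(C)C)C(C)(C)[C@@H]2[C@H]3C(O)C=C(C)[C@@H]2[C@]31C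
F10 | step 10 | (7R,9R)-7-(tert-butyldimethylsilyloxy)-9-hydroxylongipin-2-en-1-one | O[C@@H]1C[C@@H](O[Si](C)(C)C(C)(C)C)C(C)(C)[C@@H]2[C@H]3C(=O)C=C(C)[C@@H]2[C@]31C
F11 | step 10 | (7R,9R)-7-(tert-butyldimethylsilyloxy)-1-oxolongipin-2-en-9-yl (E)-2-methylbut-2-enoate | C/C=C(\C)C(=O)O[C@@H]1C[C@@H](O[Si](C)(C)C(C)(C)C)C(C)(C)[C@@H]2[C@H]3C(=O)C=C(C)[C@@H]2[C@]31C
F12 | step 10 | (7R,9R)-7-hydroxy-1-oxolongipin-2-en-9-yl (E)-2-methylbut-2-enoate | C/C=C(\C)C(=O)O[C@@H]1C[C@@H](O)C(C)(C)[C@@H]2[C@H]3C(=O)C=C(C)[C@@H]2[C@]31C
A1 | alternative 1 | bicyclo[4.2.1]nonane C11-diazo C1-ketone with C4 dioxolane side chain, C7 3-methylbutanoate and C9 silyl ether | [C@@H]1(O[Si](C)(C)C(C)(C)C)C[C@@H](OC(=O)CC(C)C)C(C)(C)[C@@H]2C(=[N+]=[N-])C(=O)[C@@]1(C)[C@H]2C3(C)OCCO3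
A2 | alternative 1 | bicyclo[4.1.1]octane C11 methyl ester with C4 dioxolane side chain (ring-contracted product) | [C@@H]1(O[Si](C)(C)C(C)(C)C)C[C@@H](OC(=O)CC(C)C)C(C)(C)[C@@H]2[C@@H](C(=O)OC)[C@@]1(C)[C@H]2C3(C)OCCO3
A3 | alternative 2 | methyl 2,4-dibromo-2-methyl-3-oxocyclobutane-1-carboxylate | COC(=O)C1C(Br)C(=O)C1(C)Br
A4 | alternative 2 | (E)-1-(4-methoxybenzyloxy)-4-methyl-3-(trimethylsilyloxy)penta-1,3-diene | COc1ccc(CO/C=C/C(O[Si](C)(C)C)=C(C)C)cc1
A5 | alternative 2 | bicyclo[4.1.1]oct-3-en-8-one with C7 silyl enol ether, C9 4-methoxybenzyl ether and C11 methyl ester | COc1ccc(CO[C@@H]2C=C(O[Si](C)(C)C)C(C)(C)[C@@H]3[C@@H](C(=O)OC)[C@@]2(C)C3=O)cc1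
A6 | alternative 3 | 1-(triethylsilyloxy)-3,5-dimethylcyclopentadiene carrying at the quaternary C10 the C9–C6 tether that ends in the (E)-alkenyl pinacolboronate | CC[Si](CC)(CC)OC1=CC(C)=C[C@@]1(C)[C@H](O[Si](C)(C)C(C)(C)C)C[C@@H](OC(=O)CC(C)C)C(C)(C)/C=C/B2OC(C)(C)C(C)(C)O2
A7 | alternative 3 | tricyclic norbornene with bridgehead triethylsilyl ether and endo C11 pinacolboronate | [C@]12(O[Si](CC)(CC)CC)C=C(C)[C@H]3[C@H](C(C)(C)[C@H](OC(=O)CC(C)C)C[C@@H](O[Si](C)(C)C(C)(C)C)[C@@]13C)[C@H]2B4OC(C)(C)C(C)(C)O4
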